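**Plan**
1. Feature: the target is a 2-acyl-6-(sec-alkyl)-4-methoxyphenol. The ketone carbon on ring carbon C2 is the only link between the benzene ring and an eight-carbon chain, and the (2E,4E,6E)-trienone of that chain is a redox isomer of the ynone ArC(=O)–C≡C–CH2–CH2–CH=CH–CO2R.
2. Retrosynthesis: first the acid-labile groups and the trienone (back to the ynone); then both bonds at the ketone carbon, C2–C(=O) and C(=O)–C(sp), giving an aryl iodide, CO and an enyne ester; then the two enoate C=C bonds (Wittig) and the aryl–CH(CH3) bond (redox-relay Heck arylation).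
3. Forward: the arene fragment is built in steps 1–7 and the enyne ester in step 8; they are joined through CO in step 9, the chain is isomerised in step 10 and unmasked in step 11. No ring is closed; the benzene ring comes from the starting phenol.
4. Stereochemistry: the single (R)-centre is set in step 3 by the chiral pyridine-oxazoline ligand on palladium and is never α to a carbonyl afterwards. The E double bonds come from stabilised ylides and from thermodynamic control in step 10.

Key step: step 9

Assumption: in step 3 the ligand is taken to deliver the aryl group selectively to one face of the (E)-alkene; which ligand enantiomer gives the (R)-centre is settled by a two-run screen.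

Step 1
Reactants: 1 2-bromo-4-methoxyphenol
Product: 2 2-bromo-4-methoxy-1-(methoxymethoxy)benzene
Conditions: NaH, MOMCl, THF, 0 °C → rt
Reagents that add atoms: chloromethyl methyl ether COCCl
Why: Williamson-type O-alkylation of the sodium phenoxide with the α-chloro ether should give the MOM acetal, which removes the acidic proton ahead of the lithiation.

Step 2
Reactants: 2 2-bromo-4-methoxy-1-(methoxymethoxy)benzene
Product: 5 [5-methoxy-2-(methoxymethoxy)phenyl]boronic acid, via aryllithium 3 (not isolated), via lithium aryltriisopropoxyborate 4 (not isolated)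
Conditions: n-BuLi, THF, −78 °C; B(OiPr)3, −78 °C → rt; 1 M HCl to pH 5, 0 °C
Reagents that add atoms: triisopropyl borate CC(C)OB(OC(C)C)OC(C)C; water O
Why: Bromine–lithium exchange at −78 °C is faster than any ortho-deprotonation, the aryllithium is captured by the borate ester, and hydrolysis of the resulting ate complex at pH 5 should free the boronic acid while the MOM acetal survives (lithiation–borylation).

Step 3
Reactants: 5 [5-methoxy-2-(methoxymethoxy)phenyl]boronic acid; 6 (E)-pent-3-en-1-ol
Product: 7 (R)-4-[5-methoxy-2-(methoxymethoxy)phenyl]pentanal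
Conditions: Pd(CH3CN)2(OTs)2 (6 mol%), Cu(OTf)2 (6 mol%), 4-tert-butyl-2-[5-(trifluoromethyl)pyridin-2-yl]-4,5-dihydrooxazole (13 mol%, the enantiomer that gives (R)-7), O2 (1 atm), 3 Å molecular sieves, DMF, rt
Reagents that add atoms: none
Why: Enantioselective redox-relay oxidative Heck arylation: the aryl group passes from boron to the cationic divalent palladium–ligand complex, migratory insertion places it on the alkene carbon remote from the hydroxyl and sets the benzylic (R)-centre under control of the chiral pyridine-oxazoline ligand, repeated β-hydride elimination and reinsertion carry palladium to the carbinol carbon where the aldehyde is released, and O2 with Cu(OTf)2 returns zerovalent palladium to the divalent state.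

Step 4
Reactants: 7 (R)-4-[5-methoxy-2-(methoxymethoxy)phenyl]pentanal; 8 tert-butyl (triphenylphosphoranylidene)acetate
Product: 9 tert-butyl (R,E)-6-[5-methoxy-2-(methoxymethoxy)phenyl]hept-2-enoate
Conditions: CH2Cl2, rt
Reagents that add atoms: none
Why: Wittig olefination with a stabilised ylide should give the E-enoate under neutral conditions, and the stereocentre, being γ to the aldehyde, cannot epimerise.

Step 5
Reactants: 9 tert-butyl (R,E)-6-[5-methoxy-2-(methoxymethoxy)phenyl]hept-2-enoate
Product: 10 tert-butyl (R,E)-6-(2-hydroxy-5-methoxyphenyl)hept-2-enoate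
Conditions: NaHSO4·SiO2, wet CH2Cl2, rt
Reagents that add atoms: none
Why: Acid-catalysed acetal hydrolysis on the mild solid acid is selective for phenolic MOM ethers, so the tert-butyl ester and the enoate should remain intact.

Step 6
Reactants: 10 tert-butyl (R,E)-6-(2-hydroxy-5-methoxyphenyl)hept-2-enoate
Product: 11 tert-butyl (R,E)-6-(2-hydroxy-3-iodo-5-methoxyphenyl)hept-2-enoate
Conditions: NIS, TsOH·H2O (10 mol%), CH3CN, 0 °C, dark
Reagents that add atoms: N-iodosuccinimide O=C1CCC(=O)N1I
Why: Electrophilic aromatic iodination is steered by the free hydroxyl group, whose para position (OMe) and one ortho position (side chain) are occupied, so iodine should enter at the remaining ortho carbon, while the electron-poor enoate does not react with NIS.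

Step 7
Reactants: 11 tert-butyl (R,E)-6-(2-hydroxy-3-iodo-5-methoxyphenyl)hept-2-enoate
Product: 12 tert-butyl (R,E)-6-[3-iodo-5-methoxy-2-(methoxymethoxy)phenyl]hept-2-enoate
Conditions: MOMCl, i-Pr2NEt, CH2Cl2, 0 °C → rt
Reagents that add atoms: chloromethyl methyl ether COCCl
Why: O-Alkylation of the hindered phenol under amine-base conditions restores the MOM acetal, which must mask the oxygen next to the iodide during the carbonylation.

Step 8
Reactants: 13 pent-4-yn-1-ol; 8 tert-butyl (triphenylphosphoranylidene)acetate
Product: 15 tert-butyl (E)-hept-2-en-6-ynoate, via pent-4-ynal 14 (not isolated)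
Conditions: PhI(OAc)2, TEMPO (10 mol%), CH2Cl2, rt; then 8, rt
Reagents that add atoms: none
Why: The TEMPO/PhI(OAc)2 oxidation stops at the aldehyde, and the volatile pent-4-ynal is trapped in the same flask by Wittig olefination with the stabilised ylide, which should give the E-enoate and leave the terminal alkyne untouched.

Step 9
Reactants: 12 tert-butyl (R,E)-6-[3-iodo-5-methoxy-2-(methoxymethoxy)phenyl]hept-2-enoate; 15 tert-butyl (E)-hept-2-en-6-ynoate; 16 carbon monoxide
Product: 17 tert-butyl (R,E)-6-{3-[(E)-8-tert-butoxy-8-oxooct-6-en-2-ynoyl]-5-methoxy-2-(methoxymethoxy)phenyl}hept-2-enoate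
Conditions: PdCl2(PPh3)2 (5 mol%), Et3N (3 equiv), CO (5 bar), THF, 40 °C, no copper salt
Reagents that add atoms: none
Why: Zerovalent palladium, formed in the flask from PdCl2(PPh3)2, inserts into the C–I bond of 12, CO then inserts to give an aroyl divalent palladium species, the terminal alkyne of 15 is transferred to it with Et3N as proton acceptor, and reductive elimination releases ynone 17, so the aryl–C(=O) and C(=O)–C(alkyne) bonds are made in one operation. This is the carbonylative Sonogashira coupling of aryl iodides with terminal alkynes, a known route to alkynones. No ring is closed and no stereocentre is formed; the benzylic (R)-centre is remote and is not touched. The step needs CO insertion to outrun direct alkynylation: the electron-rich arylpalladium intermediate migrates readily onto CO, the absence of a copper acetylide slows the direct pathway, and CO pressure keeps the aroyl species populated. The MOM ether keeps the ortho oxygen from adding to the aroylpalladium or to the ynone (which would give a chromone), and the disubstituted enoates of both partners are poor Heck acceptors at 40 °C.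

Step 10
Reactants: 17 tert-butyl (R,E)-6-{3-[(E)-8-tert-butoxy-8-oxooct-6-en-2-ynoyl]-5-methoxy-2-(methoxymethoxy)phenyl}hept-2-enoate
Product: 19 tert-butyl (2E,4E,6E)-8-{3-[(2R,5E)-7-tert-butoxy-7-oxohept-5-en-2-yl]-5-methoxy-2-(methoxymethoxy)phenyl}-8-oxoocta-2,4,6-trienoate, via allenyl ketone 18 (not isolated)
Conditions: PPh3 (20 mol%), PhOH (20 mol%), toluene, 80 °C, dark
Reagents that add atoms: none
Why: Phosphine-catalysed redox isomerisation of an ynone to a conjugated dienone: PPh3 adds to the β-alkyne carbon, proton shifts through the allenyl ketone move the unsaturation into the CH2–CH2 unit that is acidified by the ynone on one side and by the enoate on the other, and loss of PPh3 should leave the fully conjugated all-E trienone as the thermodynamic sink, with phenol as proton shuttle favouring protonation of the zwitterion over its addition to the tethered enoate.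

Step 11
Reactants: 19 tert-butyl (2E,4E,6E)-8-{3-[(2R,5E)-7-tert-butoxy-7-oxohept-5-en-2-yl]-5-methoxy-2-(methoxymethoxy)phenyl}-8-oxoocta-2,4,6-trienoate
Product: 20 (2E,4E,6E)-8-{3-[(2R,5E)-6-carboxyhex-5-en-2-yl]-2-hydroxy-5-methoxyphenyl}-8-oxoocta-2,4,6-trienoic acid
Conditions: TFA/CH2Cl2 (1:3), H2O (5 equiv), 0 °C → rt, dark
Reagents that add atoms: none
Why: Acidolysis: TFA cleaves both tert-butyl esters by E1 loss of 2-methylpropene and hydrolyses the aryl MOM acetal (its departure assisted by the hydrogen-bonding ortho ketone), and the all-E trienone, protected from light, should survive the short exposure.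

**Compound list**
1 | 2-bromo-4-methoxyphenol | Oc1ccc(OC)cc1Br | starting material
2 | 2-bromo-4-methoxy-1-(methoxymethoxy)benzene | COCOc1ccc(OC)cc1Br | intermediate
3 | [5-methoxy-2-(methoxymethoxy)phenyl]lithium | [Li]c1cc(OC)ccc1OCOC | intermediate
4 | lithium [5-methoxy-2-(methoxymethoxy)phenyl]tri(propan-2-yloxy)borate | [Li+].COCOc1ccc(OC)cc1[B-](OC(C)C)(OC(C)C)OC(C)C | intermediate
5 | [5-methoxy-2-(methoxymethoxy)phenyl]boronic acid | COCOc1ccc(OC)cc1B(O)O | intermediate
6 | (E)-pent-3-en-1-ol | C/C=C/CCO | starting material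
7 | (R)-4-[5-methoxy-2-(methoxymethoxy)phenyl]pentanal | COCOc1ccc(OC)cc1[C@H](C)CCC=O | intermediate
8 | tert-butyl (triphenylphosphoranylidene)acetate | CC(C)(C)OC(=O)C=P(c1ccccc1)(c1ccccc1)c1ccccc1 | starting material
9 | tert-butyl (R,E)-6-[5-methoxy-2-(methoxymethoxy)phenyl]hept-2-enoate | COCOc1ccc(OC)cc1[C@H](C)CC/C=C/C(=O)OC(C)(C)C | intermediate
10 | tert-butyl (R,E)-6-(2-hydroxy-5-methoxyphenyl)hept-2-enoate | Oc1ccc(OC)cc1[C@H](C)CC/C=C/C(=O)OC(C)(C)C | intermediate
11 | tert-butyl (R,E)-6-(2-hydroxy-3-iodo-5-methoxyphenyl)hept-2-enoate | Oc1c(I)cc(OC)cc1[C@H](C)CC/C=C/C(=O)OC(C)(C)C | intermediate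
12 | tert-butyl (R,E)-6-[3-iodo-5-methoxy-2-(methoxymethoxy)phenyl]hept-2-enoate | COCOc1c(I)cc(OC)cc1[C@H](C)CC/C=C/C(=O)OC(C)(C)C | intermediate
13 | pent-4-yn-1-ol | C#CCCCO | starting material
14 | pent-4-ynal | C#CCCC=O | intermediate
15 | tert-butyl (E)-hept-2-en-6-ynoate | C#CCC/C=C/C(=O)OC(C)(C)C | intermediate
16 | carbon monoxide | [C-]#[O+] | starting material
17 | tert-butyl (R,E)-6-{3-[(E)-8-tert-butoxy-8-oxooct-6-en-2-ynoyl]-5-methoxy-2-(methoxymethoxy)phenyl}hept-2-enoate | COCOc1c(C(=O)C#CCC/C=C/C(=O)OC(C)(C)C)cc(OC)cc1[C@H](C)CC/C=C/C(=O)OC(C)(C)C | intermediate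
18 | tert-butyl (R,E)-6-{3-[(E)-8-tert-butoxy-8-oxoocta-2,3,6-trienoyl]-5-methoxy-2-(methoxymethoxy)phenyl}hept-2-enoate (allene epimers) | COCOc1c(C(=O)C=C=CC/C=C/C(=O)OC(C)(C)C)cc(OC)cc1[C@H](C)CC/C=C/C(=O)OC(C)(C)C | intermediate
19 | tert-butyl (2E,4E,6E)-8-{3-[(2R,5E)-7-tert-butoxy-7-oxohept-5-en-2-yl]-5-methoxy-2-(methoxymethoxy)phenyl}-8-oxoocta-2,4,6-trienoate | COCOc1c(C(=O)/C=C/C=C/C=C/C(=O)OC(C)(C)C)cc(OC)cc1[C@H](C)CC/C=C/C(=O)OC(C)(C)C | intermediate
20 | (2E,4E,6E)-8-{3-[(2R,5E)-6-carboxyhex-5-en-2-yl]-2-hydroxy-5-methoxyphenyl}-8-oxoocta-2,4,6-trienoic acid | COc1cc(C(=O)/C=C/C=C/C=C/C(=O)O)c(O)c([C@H](C)CC/C=C/C(=O)O)c1 | target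

**Count**
Total steps: 11. Longest linear sequence: 10 steps (steps 1–7, then 9–11).

**Steps most likely to fail**

Step 10. The phosphonium zwitterion may add to the tethered enoate (carbocyclisation) before proton transfer, the growing polyene may oligomerise, or the sequence may stall at the allenyl ketone. The fallback sets out from 12 and returns at 19, bringing the trienone in preformed instead of making it by isomerisation. (E)-3-(Tributylstannyl)prop-2-en-1-ol is oxidised with MnO2 (CH2Cl2, rt) to (E)-3-(tributylstannyl)prop-2-enal F1. Vinylogous Horner–Wadsworth–Emmons olefination with tert-butyl (E)-4-(diethoxyphosphoryl)but-2-enoate (LiN(SiMe3)2, THF, −78 → 0 °C) should give tert-butyl (2E,4E,6E)-7-(tributylstannyl)hepta-2,4,6-trienoate F2. Carbonylative Stille coupling of 12, CO (16) and F2 (Pd2(dba)3, AsPh3, CO 3 bar, THF, 50 °C) would then give 19 directly, and step 11 follows unchanged.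

Step 9. Direct alkynylation without CO uptake, slow CO insertion next to the ortho MOM ether, or onward reaction of the ynone with amine or free phosphine may erode the coupling. The fallback sets out from 12 and returns at 17, making the two bonds one at a time. Reductive carbonylation of 12 (Pd(PPh3)4, CO 3 bar, slow addition of Bu3SnH, THF, 50 °C) should give tert-butyl (R,E)-6-[3-formyl-5-methoxy-2-(methoxymethoxy)phenyl]hept-2-enoate F3. Addition of alkyne 15 mediated by Zn(OTf)2 and Et3N (toluene, rt) should give tert-butyl (R,E)-6-{3-[(E)-8-tert-butoxy-1-hydroxy-8-oxooct-6-en-2-yn-1-yl]-5-methoxy-2-(methoxymethoxy)phenyl}hept-2-enoate F4 as both carbinol epimers, which is of no consequence. MnO2 (CH2Cl2, rt) then oxidises this benzylic propargylic alcohol to 17.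

Step 3. Slow boron-to-palladium transfer and protodeboronation of the electron-rich ortho-alkoxy boronic acid, biaryl formation, or insufficient site and facial selectivity in the insertion may limit the step. The fallback sets out from 5 and returns at 7. Hayashi–Miyaura conjugate addition of 5 to propan-2-yl (E)-but-2-enoate (Rh(acac)(C2H4)2, (S)-BINAP, dioxane/H2O, 100 °C) should give propan-2-yl (R)-3-[5-methoxy-2-(methoxymethoxy)phenyl]butanoate F5; the (S)-ligand is expected to give the (R)-ester by attack on the si face of the α-carbon. Reduction with i-Bu2AlH (toluene, −78 °C) gives (R)-3-[5-methoxy-2-(methoxymethoxy)phenyl]butanal F6. Wittig reaction with Ph3P=CHOMe (from (methoxymethyl)triphenylphosphonium chloride and KN(SiMe3)2, THF, 0 °C) gives 4-methoxy-2-[(2R)-5-methoxypent-4-en-2-yl]-1-(methoxymethoxy)benzene F7 as an E/Z mixture. Brief hydrolysis of the enol ether (dilute HCl, wet THF, 0 °C), under which the aryl MOM ether should persist, gives 7.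

**Further compounds**
F1 | step 10 | (E)-3-(tributylstannyl)prop-2-enal | CCCC[Sn](CCCC)(CCCC)/C=C/C=O
F2 | step 10 | tert-butyl (2E,4E,6E)-7-(tributylstannyl)hepta-2,4,6-trienoate | CCCC[Sn](CCCC)(CCCC)/C=C/C=C/C=C/C(=O)OC(C)(C)C
F3 | step 9 | tert-butyl (R,E)-6-[3-formyl-5-methoxy-2-(methoxymethoxy)phenyl]hept-2-enoate | COCOc1c(C=O)cc(OC)cc1[C@H](C)CC/C=C/C(=O)OC(C)(C)C
F4 | step 9 | tert-butyl (R,E)-6-{3-[(E)-8-tert-butoxy-1-hydroxy-8-oxooct-6-en-2-yn-1-yl]-5-methoxy-2-(methoxymethoxy)phenyl}hept-2-enoate (both carbinol epimers) | COCOc1c(C(O)C#CCC/C=C/C(=O)OC(C)(C)C)cc(OC)cc1[C@H](C)CC/C=C/C(=O)OC(C)(C)C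
F5 | step 3 | propan-2-yl (R)-3-[5-methoxy-2-(methoxymethoxy)phenyl]butanoate | COCOc1ccc(OC)cc1[C@H](C)CC(=O)OC(C)C
F6 | step 3 | (R)-3-[5-methoxy-2-(methoxymethoxy)phenyl]butanal | COCOc1ccc(OC)cc1[C@H](C)CC=O
F7 | step 3 | 4-methoxy-2-[(2R)-5-methoxypent-4-en-2-yl]-1-(methoxymethoxy)benzene (E/Z mixture) | COCOc1ccc(OC)cc1[C@H](C)CC=COC
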